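**Retrosynthetic overview**
- Target ⇐ one hydrogenation of a 3-aroyl-1H-indene penta-benzyl ether: H2 adds syn, opposite the aryl group on the only stereocentre, which sets C1 and C2 and removes all benzyl groups.
- Aroyl C–C bond ⇐ carbonylative Stille coupling of the enol triflate of a 2,3-diarylindan-1-one.
- Five-membered ring (the only ring made; the arenes are bought) ⇐ catalytic asymmetric Nazarov closure of an achiral α-aryl chalcone, which passes through a dearomatised arenium ion and sets C3.
- Chalcone ⇐ Knoevenagel condensation of 4-(benzyloxy)benzaldehyde with a deoxybenzoin made by palladium-catalysed ketone α-arylation.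

Assumption: the target is taken exactly as the SMILES encodes it, the (1R,2R,3R) isomer with the aroyl group at C1 and the aryl groups at C2 and C3 all on one face of the indane (all-cis); this is the less stable C1 epimer, so C1 is set last and never exposed to acid or base.

**Step 1**
Reactants: 1 1-[3,5-bis(benzyloxy)phenyl]ethan-1-one; 2 1,3-bis(benzyloxy)-5-bromobenzene
Product: 3 1,2-bis[3,5-bis(benzyloxy)phenyl]ethan-1-one
Conditions: Pd2(dba)3 (1.5 mol%), Xantphos (3.6 mol%), NaOtBu (2.2 equiv), THF, 70 °C; 1.2 equiv of 1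
Reagents that add atoms: none
Why: Palladium-catalysed ketone α-arylation (Buchwald–Hartwig type) works well for aryl methyl ketones with aryl bromides, and the more acidic deoxybenzoin product rests as its enolate, which stops a second arylation; no stereocentre is formed.

**Step 2**
Reactants: 3 1,2-bis[3,5-bis(benzyloxy)phenyl]ethan-1-one; 4 4-(benzyloxy)benzaldehyde
Product: 5 (E)-1,2-bis[3,5-bis(benzyloxy)phenyl]-3-[4-(benzyloxy)phenyl]prop-2-en-1-one
Conditions: piperidine (0.3 equiv), AcOH (0.3 equiv), toluene, reflux, Dean–Stark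
Reagents that add atoms: none
Why: Knoevenagel condensation of the doubly activated methylene with removal of water gives the thermodynamically preferred E enone (β-aryl trans to the aroyl group), the geometry that puts H on the inside of the U-shaped cation needed in step 3.

**Step 3**
Reactants: 5 (E)-1,2-bis[3,5-bis(benzyloxy)phenyl]-3-[4-(benzyloxy)phenyl]prop-2-en-1-one
Product: 7 (2R,3R)-4,6-bis(benzyloxy)-2-[3,5-bis(benzyloxy)phenyl]-3-[4-(benzyloxy)phenyl]-2,3-dihydro-1H-inden-1-one, via enol 6 (not isolated)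
Conditions: 3,3'-bis(2,4,6-triisopropylphenyl)-1,1'-binaphthyl-2,2'-diyl N-triflylphosphoramide (10 mol%, whichever enantiomer delivers 7), CHCl3, 5 Å MS, 0 to 30 °C; one recrystallisation to raise ee
Reagents that add atoms: none
Why: Proposed new method: the strong chiral acid O-protonates the enone to a hydroxypentadienyl cation whose second "vinyl" arm is the electron-rich 3,5-dialkoxyphenyl ring; conrotatory 4π closure inside the contact ion pair (sense of rotation imposed by the chiral phosphoramide anion) breaks the aromaticity of that ring to an arenium ion and creates C3, then proton loss rearomatises and enol 6 tautomerises to the more stable trans ketone (C2 is erased in step 4 anyway); the closest known reactions are the racemic trifluoroacetic-acid Nazarov cyclisation of such 3,5-dialkoxyphenyl α-aryl chalcones to 2,3-diarylindanones and the asymmetric Nazarov cyclisation of divinyl ketones with chiral N-triflylphosphoramides; the acid antipode that gives 3R cannot be predicted and is fixed in a first small run.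

**Step 4**
Reactants: 7 (2R,3R)-4,6-bis(benzyloxy)-2-[3,5-bis(benzyloxy)phenyl]-3-[4-(benzyloxy)phenyl]-2,3-dihydro-1H-inden-1-one
Product: 8 (1R)-5,7-bis(benzyloxy)-2-[3,5-bis(benzyloxy)phenyl]-1-[4-(benzyloxy)phenyl]-1H-inden-3-yl trifluoromethanesulfonate
Conditions: KN(SiMe3)2 (1.0 equiv) added slowly to 7, THF, −78 °C; then PhNTf2 (1.1 equiv), −78 to 0 °C; cold 0.5 M HCl quench
Reagents that add atoms: N-phenylbis(trifluoromethanesulfonimide), O=S(=O)(N(c1ccccc1)S(=O)(=O)C(F)(F)F)C(F)(F)F
Why: Enolate O-triflation: only C2 has an α-hydrogen so one enol triflate forms, the C2 centre is deliberately erased, and with base never in excess at −78 °C the much less acidic doubly benzylic C–H at the aryl-bearing carbon is untouched, so that centre keeps its configuration.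

**Step 5**
Reactants: 9 1-(benzyloxy)-4-bromobenzene
Product: 11 tributyl[4-(benzyloxy)phenyl]stannane, via aryllithium 10 (not isolated)
Conditions: n-BuLi (1.05 equiv), THF, −78 °C; then Bu3SnCl, −78 °C to rt
Reagents that add atoms: tributyltin chloride, CCCC[Sn](CCCC)(CCCC)Cl
Why: Bromine–lithium exchange is far faster than any attack on the benzyl ether at −78 °C, and the aryllithium is trapped cleanly on tin to give the air-stable stannane.

**Step 6**
Reactants: 8 (1R)-5,7-bis(benzyloxy)-2-[3,5-bis(benzyloxy)phenyl]-1-[4-(benzyloxy)phenyl]-1H-inden-3-yl trifluoromethanesulfonate; 11 tributyl[4-(benzyloxy)phenyl]stannane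
Product: 12 [(1S)-5,7-bis(benzyloxy)-2-[3,5-bis(benzyloxy)phenyl]-1-[4-(benzyloxy)phenyl]-1H-inden-3-yl][4-(benzyloxy)phenyl]methanone
Conditions: Pd(PPh3)4 (5 mol%), LiCl (3 equiv), CO (3 bar), THF, 55 °C; MeCN/hexane partition to remove tin, short neutral silica plug, used the same day
Reagents that add atoms: carbon monoxide, [C-]#[O+]
Why: Carbonylative Stille coupling: oxidative addition of the enol triflate, CO insertion (favoured over direct coupling at this hindered site under CO pressure) and transmetalation from tin give the aryl ketone without any base, so the acidic vinylogous C–H at the stereocentre is not ionised and its configuration is kept.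

**Step 7**
Reactants: 12 [(1S)-5,7-bis(benzyloxy)-2-[3,5-bis(benzyloxy)phenyl]-1-[4-(benzyloxy)phenyl]-1H-inden-3-yl][4-(benzyloxy)phenyl]methanone
Product: 14 [(1R,2R,3R)-2-(3,5-dihydroxyphenyl)-4,6-dihydroxy-3-(4-hydroxyphenyl)-2,3-dihydro-1H-inden-1-yl](4-hydroxyphenyl)methanone, via pentaphenol enone 13 (not isolated)
Conditions: H2 (4 bar), 10% Pd/C, EtOAc/EtOH 1:1, rt; filtration, reversed-phase chromatography with 0.1% HCO2H
Reagents that add atoms: none
Why: Heterogeneous catalytic hydrogenation: the benzyl ethers are hydrogenolysed first, then the tetrasubstituted enone C=C takes up H2 by syn addition from the face opposite the C3 aryl group, which places the aroyl group at C1 and the aryl group at C2 on the same face as the C3 aryl group (all-cis, 1R,2R,3R), and the neutral medium leaves the kinetically set C1 alone.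

**Compound list**
1 | 1-[3,5-bis(benzyloxy)phenyl]ethan-1-one | CC(=O)c1cc(OCc2ccccc2)cc(OCc2ccccc2)c1 | starting material
2 | 1,3-bis(benzyloxy)-5-bromobenzene | Brc1cc(OCc2ccccc2)cc(OCc2ccccc2)c1 | starting material
3 | 1,2-bis[3,5-bis(benzyloxy)phenyl]ethan-1-one | O=C(Cc1cc(OCc2ccccc2)cc(OCc2ccccc2)c1)c1cc(OCc2ccccc2)cc(OCc2ccccc2)c1 | intermediate
4 | 4-(benzyloxy)benzaldehyde | O=Cc1ccc(OCc2ccccc2)cc1 | starting material
5 | (E)-1,2-bis[3,5-bis(benzyloxy)phenyl]-3-[4-(benzyloxy)phenyl]prop-2-en-1-one | O=C(c1cc(OCc2ccccc2)cc(OCc2ccccc2)c1)/C(c1cc(OCc2ccccc2)cc(OCc2ccccc2)c1)=C/c1ccc(OCc2ccccc2)cc1 | intermediate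
6 | (1S)-5,7-bis(benzyloxy)-2-[3,5-bis(benzyloxy)phenyl]-1-[4-(benzyloxy)phenyl]-1H-inden-3-ol (enol of 7) | OC1=C(c2cc(OCc3ccccc3)cc(OCc3ccccc3)c2)[C@H](c2ccc(OCc3ccccc3)cc2)c2c(OCc3ccccc3)cc(OCc3ccccc3)cc21 | intermediate
7 | (2R,3R)-4,6-bis(benzyloxy)-2-[3,5-bis(benzyloxy)phenyl]-3-[4-(benzyloxy)phenyl]-2,3-dihydro-1H-inden-1-one (trans) | O=C1[C@@H](c2cc(OCc3ccccc3)cc(OCc3ccccc3)c2)[C@H](c2ccc(OCc3ccccc3)cc2)c2c(OCc3ccccc3)cc(OCc3ccccc3)cc21 | intermediate
8 | (1R)-5,7-bis(benzyloxy)-2-[3,5-bis(benzyloxy)phenyl]-1-[4-(benzyloxy)phenyl]-1H-inden-3-yl trifluoromethanesulfonate | O=S(=O)(OC1=C(c2cc(OCc3ccccc3)cc(OCc3ccccc3)c2)[C@H](c2ccc(OCc3ccccc3)cc2)c2c(OCc3ccccc3)cc(OCc3ccccc3)cc21)C(F)(F)F | intermediate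
9 | 1-(benzyloxy)-4-bromobenzene | Brc1ccc(OCc2ccccc2)cc1 | starting material
10 | [4-(benzyloxy)phenyl]lithium | [Li]c1ccc(OCc2ccccc2)cc1 | intermediate
11 | tributyl[4-(benzyloxy)phenyl]stannane | CCCC[Sn](CCCC)(CCCC)c1ccc(OCc2ccccc2)cc1 | intermediate
12 | [(1S)-5,7-bis(benzyloxy)-2-[3,5-bis(benzyloxy)phenyl]-1-[4-(benzyloxy)phenyl]-1H-inden-3-yl][4-(benzyloxy)phenyl]methanone | O=C(c1ccc(OCc2ccccc2)cc1)C1=C(c2cc(OCc3ccccc3)cc(OCc3ccccc3)c2)[C@H](c2ccc(OCc3ccccc3)cc2)c2c(OCc3ccccc3)cc(OCc3ccccc3)cc12 | intermediate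
13 | [(1S)-2-(3,5-dihydroxyphenyl)-5,7-dihydroxy-1-(4-hydroxyphenyl)-1H-inden-3-yl](4-hydroxyphenyl)methanone | O=C(c1ccc(O)cc1)C1=C(c2cc(O)cc(O)c2)[C@H](c2ccc(O)cc2)c2c(O)cc(O)cc12 | intermediate
14 | [(1R,2R,3R)-2-(3,5-dihydroxyphenyl)-4,6-dihydroxy-3-(4-hydroxyphenyl)-2,3-dihydro-1H-inden-1-yl](4-hydroxyphenyl)methanone | O=C(c1ccc(O)cc1)[C@H]1c2cc(O)cc(O)c2[C@@H](c2ccc(O)cc2)[C@H]1c1cc(O)cc(O)c1 | target

The aryl-bearing sp3 carbon keeps one spatial arrangement from 6 to 14; its CIP letter changes only because the priorities of its neighbours change.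

**Totals and risks**
Total step count: 7. Longest linear sequence: 6 (steps 1, 2, 3, 4, 6, 7).

Step 3 is the most likely to fail: the enantioselectivity of an acid-catalysed Nazarov closure of a non-chelating aryl vinyl ketone is unproven, and the acid could attack benzyl ethers. The fallback sets C3 by rhodium-catalysed asymmetric conjugate arylation instead of electrocyclisation. It sets out from 3: heating with N,N-dimethylformamide dimethyl acetal in toluene at 100 °C gives the enaminone (E)-3-(dimethylamino)-1,2-bis[3,5-bis(benzyloxy)phenyl]prop-2-en-1-one F1. Trifluoroacetic acid in CH2Cl2 closes it by Friedel–Crafts addition and loss of dimethylamine to the achiral indenone 4,6-bis(benzyloxy)-2-[3,5-bis(benzyloxy)phenyl]-1H-inden-1-one F2. Then [RhCl(C2H4)2]2 with a chiral bicyclic diene ligand, 4-(benzyloxy)phenylboronic acid and aqueous KOH in dioxane at 30 °C adds the aryl group to C3 (Hayashi–Miyaura 1,4-addition), and protonation to the trans ketone brings the route back at 7.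

Step 6 is the second risk: the enol triflate is tetrasubstituted and hindered, CO-free coupling can compete, and 12 is a strong vinylogous carbon acid whose single stereocentre racemises with any base. The fallback makes the C–C bond by Nozaki–Hiyama–Kishi addition and adjusts the oxidation level afterwards. It sets out from 8: CrCl2 (4 equiv) and NiCl2 (2 mol%) in DMF with aldehyde 4 give the allylic alcohol [4-(benzyloxy)phenyl][(1S)-5,7-bis(benzyloxy)-2-[3,5-bis(benzyloxy)phenyl]-1-[4-(benzyloxy)phenyl]-1H-inden-3-yl]methanol F3 as both carbinol epimers, which is configurationally robust and can be stored. MnO2 in CH2Cl2 at rt then releases the enone under neutral conditions right before the hydrogenation, so the route comes back at 12.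

Step 7 is the third risk: one hydrogenation has three jobs, and palladium-mediated double-bond migration (loss of ee), reduction of the aryl ketone or epimerisation at C1 would each spoil it. The fallback saturates the ring alkene before the ketone exists. It sets out from 8 through the allylic alcohol F3 described above. Homogeneous hydrogenation with [Ir(cod)(PCy3)(py)]PF6 under H2 in CH2Cl2 reduces tetrasubstituted alkenes and leaves benzyl ethers alone; it adds H2 opposite the C3 aryl group to give the all-cis carbinol [4-(benzyloxy)phenyl][(1R,2R,3R)-4,6-bis(benzyloxy)-2-[3,5-bis(benzyloxy)phenyl]-3-[4-(benzyloxy)phenyl]-2,3-dihydro-1H-inden-1-yl]methanol F4. Unbuffered Dess–Martin periodinane in CH2Cl2 at 0 °C gives the all-cis ketone [4-(benzyloxy)phenyl][(1R,2R,3R)-4,6-bis(benzyloxy)-2-[3,5-bis(benzyloxy)phenyl]-3-[4-(benzyloxy)phenyl]-2,3-dihydro-1H-inden-1-yl]methanone F5 without touching C1–H. A short hydrogenolysis (H2 1 bar, Pd/C, EtOAc) then brings the route back at 14.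

**Further compounds**
F1 | step 3 | (E)-3-(dimethylamino)-1,2-bis[3,5-bis(benzyloxy)phenyl]prop-2-en-1-one | CN(C)/C=C(\c1cc(OCc2ccccc2)cc(OCc2ccccc2)c1)C(=O)c1cc(OCc2ccccc2)cc(OCc2ccccc2)c1
F2 | step 3 | 4,6-bis(benzyloxy)-2-[3,5-bis(benzyloxy)phenyl]-1H-inden-1-one | O=C1C(c2cc(OCc3ccccc3)cc(OCc3ccccc3)c2)=Cc2c(OCc3ccccc3)cc(OCc3ccccc3)cc21
F3 | step 6 | [4-(benzyloxy)phenyl][(1S)-5,7-bis(benzyloxy)-2-[3,5-bis(benzyloxy)phenyl]-1-[4-(benzyloxy)phenyl]-1H-inden-3-yl]methanol (both carbinol epimers) | OC(c1ccc(OCc2ccccc2)cc1)C1=C(c2cc(OCc3ccccc3)cc(OCc3ccccc3)c2)[C@H](c2ccc(OCc3ccccc3)cc2)c2c(OCc3ccccc3)cc(OCc3ccccc3)cc12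
F4 | step 7 | [4-(benzyloxy)phenyl][(1R,2R,3R)-4,6-bis(benzyloxy)-2-[3,5-bis(benzyloxy)phenyl]-3-[4-(benzyloxy)phenyl]-2,3-dihydro-1H-inden-1-yl]methanol (both carbinol epimers) | OC(c1ccc(OCc2ccccc2)cc1)[C@H]1c2cc(OCc3ccccc3)cc(OCc3ccccc3)c2[C@@H](c2ccc(OCc3ccccc3)cc2)[C@H]1c1cc(OCc2ccccc2)cc(OCc2ccccc2)c1
F5 | step 7 | [4-(benzyloxy)phenyl][(1R,2R,3R)-4,6-bis(benzyloxy)-2-[3,5-bis(benzyloxy)phenyl]-3-[4-(benzyloxy)phenyl]-2,3-dihydro-1H-inden-1-yl]methanone | O=C(c1ccc(OCc2ccccc2)cc1)[C@H]1c2cc(OCc3ccccc3)cc(OCc3ccccc3)c2[C@@H](c2ccc(OCc3ccccc3)cc2)[C@H]1c1cc(OCc2ccccc2)cc(OCc2ccccc2)c1
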